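**Retrosynthetic overview**
- The C7–OH and both phenol O–H bonds are freed last, by one hydrogenolysis of an O–NHPh bond and two O–benzyl bonds.
- The C7–O bond and the C7 stereocentre come from a one-flask 1,4-reduction/α-aminoxylation of an E-enone (C6=C7–C8=O), with the oxygen taken from nitrosobenzene.
- The C6=C7 bond comes from cross-metathesis of a terminal alkene with oct-1-en-3-one, which brings in C7–C13.
- The aryl–C1 bond and the C2 acetate come from aryl Grignard opening of an (R)-epoxide followed by acetylation; C2 is set beforehand by organocatalytic α-chlorination of hept-6-enal.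
- Rings: the arene is bought; the only ring made is a transient oxirane (step 2), opened in the same flask.

Assumption: the target is read as the (2R,7R) isomer, and hept-6-enal, 1,3-bis(benzyloxy)-5-bromobenzene and oct-1-en-3-one are taken as purchasable.

**Step 1**
Reactants: 1 hept-6-enal
Product: 3 (S)-2-chlorohept-6-en-1-ol, via (S)-2-chlorohept-6-enal 2 (not isolated)
Conditions: NCS (1.3 equiv), (2R,5R)-2,5-diphenylpyrrolidine (10 mol%), CH2Cl2, rt; then MeOH, NaBH4, 0 °C
Reagents that add atoms: N-chlorosuccinimide, O=C1CCC(=O)N1Cl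
Why: Enamine catalysis (organocatalytic α-chlorination of an aldehyde), in which the phenyl group of the C2-symmetric pyrrolidine next to the enamine carbon is expected to block one face so that Cl enters from the other and sets 2S, and NaBH4 reduces the configurationally labile chloro aldehyde at once.

**Step 2**
Reactants: 3 (S)-2-chlorohept-6-en-1-ol; 4 1,3-bis(benzyloxy)-5-bromobenzene
Product: 8 (R)-1-[3,5-bis(benzyloxy)phenyl]hept-6-en-2-yl acetate, via (R)-2-(pent-4-en-1-yl)oxirane 5 (not isolated), via 3,5-bis(benzyloxy)phenylmagnesium bromide 6 (not isolated), via bromomagnesium (R)-1-[3,5-bis(benzyloxy)phenyl]hept-6-en-2-olate 7 (not isolated)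
Conditions: 3, NaH (1.1 equiv), THF, 0 °C→rt (gives 5); separately 4, Mg, THF, 50 °C (gives 6, 1.4 equiv); 6 + CuI (10 mol%) added to 5, −30→0 °C; then Ac2O (4 equiv), DMAP (10 mol%), 0 °C→rt
Reagents that add atoms: acetic anhydride, CC(=O)OC(C)=O
Why: Intramolecular Williamson closure (SN2, inversion, 2S chloride to 2R epoxide), then CuI-catalysed SN2 opening by the aryl Grignard reagent at the unsubstituted oxirane carbon (C2 untouched) and acylation of the magnesium alkoxide in the same pot, so no new stereocentre is made and the volatile epoxide is never isolated.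

**Step 3**
Reactants: 8 (R)-1-[3,5-bis(benzyloxy)phenyl]hept-6-en-2-yl acetate; 9 oct-1-en-3-one
Product: 10 (2R,6E)-1-[3,5-bis(benzyloxy)phenyl]-8-oxotridec-6-en-2-yl acetate
Conditions: 9 (3 equiv), second-generation Hoveyda–Grubbs catalyst RuCl2(H2IMes)(=CH-C6H4-2-OiPr) (3 mol%), CH2Cl2, 40 °C
Reagents that add atoms: none
Why: Olefin cross-metathesis between a terminal alkene that homodimerises fast and an electron-poor vinyl ketone that homodimerises slowly is selective for the cross product and gives the E-enone, with ethene leaving.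

**Step 4**
Reactants: 10 (2R,6E)-1-[3,5-bis(benzyloxy)phenyl]-8-oxotridec-6-en-2-yl acetate
Product: 13 (2R,7R)-1-[3,5-bis(benzyloxy)phenyl]-8-oxo-7-[(phenylamino)oxy]tridecan-2-yl acetate, via Z-trichlorosilyl enolate 11 (not isolated), via N-trichlorosilyl aminooxy ketone 12 (not isolated)
Conditions: enantiopure BINAPO [2,2'-bis(diphenylphosphoryl)-1,1'-binaphthyl] (10 mol%), HSiCl3 (1.2 equiv), CH2Cl2, −40→0 °C; excess HSiCl3 removed in vacuo; CH2Cl2/EtCN, −78 °C, PhNO (1.2 equiv, slow addition); then cold H2O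
Reagents that add atoms: nitrosobenzene, O=Nc1ccccc1
Why: Proposed new method: a chiral Lewis-base-catalysed reductive α-aminoxylation, in which the bis(phosphine oxide) activates HSiCl3 to deliver hydride to C6 of the s-cis enone through a six-membered transition state and so gives only the C7=C8 Z-trichlorosilyl enolate 11 (oxygen can then enter at C7 but not C9), after which the catalyst-bound cationic hypervalent silicon holds nitrosobenzene through nitrogen and passes its oxygen to C7 in a closed six-membered array whose BINAPO ligand differentiates the enolate faces to set 7R (the sense of induction cannot be read from precedent, so the catalyst antipode is fixed on the first analytical run); the closest known reactions are the Lewis-base-catalysed reductive aldol of enones with HSiCl3 and the silyl-Lewis-acid-promoted O-selective nitroso aldol of silyl enol ethers.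

**Step 5**
Reactants: 13 (2R,7R)-1-[3,5-bis(benzyloxy)phenyl]-8-oxo-7-[(phenylamino)oxy]tridecan-2-yl acetate
Product: 14 (2R,7R)-1-(3,5-dihydroxyphenyl)-7-hydroxy-8-oxotridecan-2-yl acetate
Conditions: H2 (1 atm), Pd(OH)2/C (20 wt%), EtOAc, rt
Reagents that add atoms: none
Why: Heterogeneous hydrogenolysis cleaves the weak N–O bond and both aryl benzyl ethers, while the aliphatic ketone, the non-benzylic acetate and both stereocentres are left alone.

**Compound list**
1 | hept-6-enal | C=CCCCCC=O | starting material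
2 | (S)-2-chlorohept-6-enal | C=CCCC[C@H](Cl)C=O | intermediate
3 | (S)-2-chlorohept-6-en-1-ol | C=CCCC[C@H](Cl)CO | intermediate
4 | 1,3-bis(benzyloxy)-5-bromobenzene | Brc1cc(OCc2ccccc2)cc(OCc2ccccc2)c1 | starting material
5 | (R)-2-(pent-4-en-1-yl)oxirane | C=CCCC[C@@H]1CO1 | intermediate
6 | 3,5-bis(benzyloxy)phenylmagnesium bromide | Br[Mg]c1cc(OCc2ccccc2)cc(OCc2ccccc2)c1 | intermediate
7 | bromomagnesium (R)-1-[3,5-bis(benzyloxy)phenyl]hept-6-en-2-olate | C=CCCC[C@H](Cc1cc(OCc2ccccc2)cc(OCc2ccccc2)c1)O[Mg]Br | intermediate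
8 | (R)-1-[3,5-bis(benzyloxy)phenyl]hept-6-en-2-yl acetate | C=CCCC[C@H](Cc1cc(OCc2ccccc2)cc(OCc2ccccc2)c1)OC(C)=O | intermediate
9 | oct-1-en-3-one | C=CC(=O)CCCCC | starting material
10 | (2R,6E)-1-[3,5-bis(benzyloxy)phenyl]-8-oxotridec-6-en-2-yl acetate | CCCCCC(=O)/C=C/CCC[C@H](Cc1cc(OCc2ccccc2)cc(OCc2ccccc2)c1)OC(C)=O | intermediate
11 | (2R,7Z)-1-[3,5-bis(benzyloxy)phenyl]-8-(trichlorosilyloxy)tridec-7-en-2-yl acetate | CCCCC/C(O[Si](Cl)(Cl)Cl)=C/CCCC[C@H](Cc1cc(OCc2ccccc2)cc(OCc2ccccc2)c1)OC(C)=O | intermediate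
12 | (2R,7R)-1-[3,5-bis(benzyloxy)phenyl]-8-oxo-7-{[phenyl(trichlorosilyl)amino]oxy}tridecan-2-yl acetate | CCCCCC(=O)[C@H](ON(c1ccccc1)[Si](Cl)(Cl)Cl)CCCC[C@H](Cc1cc(OCc2ccccc2)cc(OCc2ccccc2)c1)OC(C)=O | intermediate
13 | (2R,7R)-1-[3,5-bis(benzyloxy)phenyl]-8-oxo-7-[(phenylamino)oxy]tridecan-2-yl acetate | CCCCCC(=O)[C@H](ONc1ccccc1)CCCC[C@H](Cc1cc(OCc2ccccc2)cc(OCc2ccccc2)c1)OC(C)=O | intermediate
14 | (2R,7R)-1-(3,5-dihydroxyphenyl)-7-hydroxy-8-oxotridecan-2-yl acetate (CNP0374719.1) | CCCCCC(=O)[C@H](O)CCCC[C@H](Cc1cc(O)cc(O)c1)OC(C)=O | target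

**Step count and risk**
Total steps: 5. Longest linear sequence: 5 (1 → 3 → 8 → 10 → 13 → 14).

Step 4 (the proposed new step) is the most likely to fail. The risks are a racemic background reaction of the free trichlorosilyl enolate, attack on nitrogen instead of oxygen, reduction of PhNO by leftover HSiCl3, and an unknown sense of induction. C2 serves as an internal reference, so the 7R/7S ratio can be read directly by HPLC or NMR and the BINAPO enantiomer chosen so that 7R dominates. The fallback uses known chemistry, sets out from 10 and comes back at 14. Enone 10 undergoes 1,4-hydrosilylation (Et3SiH, RhCl(PPh3)3 cat., THF, 50 °C) to the silyl enol ether (2R,7Z)-1-[3,5-bis(benzyloxy)phenyl]-8-(triethylsilyloxy)tridec-7-en-2-yl acetate F1. Shi asymmetric epoxidation follows (D-fructose-derived Shi ketone 30 mol%, KHSO5 as 2KHSO5·KHSO4·K2SO4, K2CO3, Bu4NHSO4, MeCN/dimethoxymethane/aq. Na2B4O7 buffer, 0 °C). In the spiro transition-state model the lone vinylic hydrogen at C7 fixes the approach, so oxygen goes to the C7 face that gives 7R. The product is the silyloxy epoxide (2R)-1-[3,5-bis(benzyloxy)phenyl]-6-[(2R,3S)-3-pentyl-3-(triethylsilyloxy)oxiran-2-yl]hexan-2-yl acetate F2, which collapses on mildly acidic work-up to the hydroxy ketone (2R,7R)-1-[3,5-bis(benzyloxy)phenyl]-7-hydroxy-8-oxotridecan-2-yl acetate F3. F3 is then debenzylated under the step 5 conditions (no aniline present) to give 14.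

Step 1 is the second risk. The α-chloro aldehyde can racemise or be chlorinated twice before reduction, and the enantiomeric excess and absolute sense must be confirmed on 3 by chiral GC. The fallback sets out from 1 and comes back at 5. L-Proline-catalysed α-aminoxylation of 1 (L-proline 20 mol%, PhNO, CHCl3, 4 °C) gives (R)-2-[(phenylamino)oxy]hept-6-enal F4, reduced in the same pot (NaBH4, EtOH) to (R)-2-[(phenylamino)oxy]hept-6-en-1-ol F5. N–O cleavage (Zn, AcOH) gives (R)-hept-6-ene-1,2-diol F6. Treatment with NaH and 1-(p-tolylsulfonyl)imidazole in THF sulfonylates the primary hydroxyl to (R)-2-hydroxyhept-6-en-1-yl 4-methylbenzenesulfonate F7, which closes with retention at C2 to epoxide 5. The THF solution of 5 then enters step 2 at the Grignard addition.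

Step 5 is the third risk. The aniline set free can slow benzyl ether hydrogenolysis on palladium and can condense with the ketone (reductive amination). The fallback avoids hydrogenation altogether, sets out from 13 and comes back at 14. Zn in AcOH/THF cleaves the N–O bond to the hydroxy ketone (2R,7R)-1-[3,5-bis(benzyloxy)phenyl]-7-hydroxy-8-oxotridecan-2-yl acetate F8 (the same substance as F3), from which aniline is washed out. BCl3 with pentamethylbenzene as benzyl cation scavenger (CH2Cl2, −78 °C) then removes both aryl benzyl ethers without touching the acetate or the ketol, giving 14.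

**Further compounds**
F1 | step 4 | (2R,7Z)-1-[3,5-bis(benzyloxy)phenyl]-8-(triethylsilyloxy)tridec-7-en-2-yl acetate | CCCCC/C(O[Si](CC)(CC)CC)=C/CCCC[C@H](Cc1cc(OCc2ccccc2)cc(OCc2ccccc2)c1)OC(C)=O
F2 | step 4 | (2R)-1-[3,5-bis(benzyloxy)phenyl]-6-[(2R,3S)-3-pentyl-3-(triethylsilyloxy)oxiran-2-yl]hexan-2-yl acetate | CCCCC[C@@]1(O[Si](CC)(CC)CC)O[C@@H]1CCCC[C@H](Cc1cc(OCc2ccccc2)cc(OCc2ccccc2)c1)OC(C)=O
F3 | step 4 | (2R,7R)-1-[3,5-bis(benzyloxy)phenyl]-7-hydroxy-8-oxotridecan-2-yl acetate | CCCCCC(=O)[C@H](O)CCCC[C@H](Cc1cc(OCc2ccccc2)cc(OCc2ccccc2)c1)OC(C)=O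
F4 | step 1 | (R)-2-[(phenylamino)oxy]hept-6-enal | C=CCCC[C@@H](ONc1ccccc1)C=O
F5 | step 1 | (R)-2-[(phenylamino)oxy]hept-6-en-1-ol | C=CCCC[C@@H](ONc1ccccc1)CO
F6 | step 1 | (R)-hept-6-ene-1,2-diol | C=CCCC[C@@H](O)CO
F7 | step 1 | (R)-2-hydroxyhept-6-en-1-yl 4-methylbenzenesulfonate | C=CCCC[C@@H](O)COS(=O)(=O)c1ccc(C)cc1
F8 | step 5 | (2R,7R)-1-[3,5-bis(benzyloxy)phenyl]-7-hydroxy-8-oxotridecan-2-yl acetate | CCCCCC(=O)[C@H](O)CCCC[C@H](Cc1cc(OCc2ccccc2)cc(OCc2ccccc2)c1)OC(C)=O
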